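**Retrosynthetic overview**
- The target comes from a 4-bromo-3-[(R)-1-hydroxybutyl]-5-(tribromomethyl)butenolide by E1cB loss of HBr; the exocyclic C=CBr2 is the last bond made.
- The butenolide (the only ring, closed once, in the key step) is cut at C4–C5: a β-magnesiated β-bromoacrylate (carbanion on the acrylate β-carbon, a homoenolate-type d3 reagent) adds to the carbonyl carbon of bromal, and the alkoxide lactonises onto the cis ester in the same flask.
- That carbanion comes from ester-directed Br/Mg exchange of ethyl (R)-2-(dibromomethylene)-3-hydroxyhexanoate, its OH masked in the flask as the Me3Si ether.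
- The (R)-carbinol comes from CBS reduction of ethyl 2-(dibromomethylene)-3-oxohexanoate.
- That enone comes from Ramirez olefination of ethyl 2,3-dioxohexanoate, made by oxidising ethyl 3-oxohexanoate.

Assumption: the target is the (R)-alcohol encoded by the SMILES; ring locants are O1, C2 (C=O), C3 (side chain), C4 (Br), C5 (=CBr2).

**Route**

Step 1
Reactants: 1 ethyl 3-oxohexanoate
Product: 2 ethyl 2,3-dioxohexanoate
Conditions: Dess–Martin periodinane (2.5 equiv), pyridine (5 equiv), CH2Cl2, 0 °C → rt, 16 h; filter, concentrate, bulb-to-bulb distil (anhydrous)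
Reagents that add atoms: Dess–Martin periodinane, CC(=O)OI1(OC(C)=O)(OC(C)=O)OC(=O)c2ccccc12
Why: Periodinane α-oxidation of a 1,3-dicarbonyl to the vicinal tricarbonyl: the pentavalent iodine reagent transfers acetate oxygen twice to the doubly activated C2 methylene (far more enolised than the C4 methylene) and the resulting gem-diacetate collapses to the ketone, so the new carbonyl oxygen comes from the periodinane; no stereocenter is formed.

Step 2
Reactants: 2 ethyl 2,3-dioxohexanoate; 3 carbon tetrabromide
Product: 4 ethyl 2-(dibromomethylene)-3-oxohexanoate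
Conditions: CBr4 (1.5 equiv), PPh3 (3.0 equiv), CH2Cl2, 0 °C, 15 min; then 2, 0 °C → rt
Reagents that add atoms: carbon tetrabromide 3, BrC(Br)(Br)Br
Why: Ramirez dibromo-olefination (first half of the Corey–Fuchs sequence): the pre-formed ylide Ph3P=CBr2 reacts in Wittig fashion at the central carbonyl, the most electrophilic of the three as in dialkyl ketomalonates; no stereocenter is formed.

Step 3
Reactants: 4 ethyl 2-(dibromomethylene)-3-oxohexanoate
Product: 5 ethyl (3R)-2-(dibromomethylene)-3-hydroxyhexanoate
Conditions: (S)-Me-CBS oxazaborolidine [(S)-1-methyl-3,3-diphenyltetrahydro-1H,3H-pyrrolo[1,2-c][1,3,2]oxazaborole] (15 mol %), BH3·SMe2 (0.7 equiv), toluene, −30 °C; MeOH, then 1 M HCl work-up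
Reagents that add atoms: none
Why: Corey–Bakshi–Shibata reduction: the ketone binds the ring boron anti to its large α-branched dibromovinyl ester arm with n-propyl as the small arm, so the (S)-catalyst delivers hydride to the face that gives the (R)-carbinol (same sense as acetophenone to (R)-1-phenylethanol), while the ester and the electron-poor alkene are inert to borane at −30 °C.

Step 4
Reactants: 5 ethyl (3R)-2-(dibromomethylene)-3-hydroxyhexanoate; 6 tribromoacetaldehyde (bromal)
Product: 11 4-bromo-3-[(1R)-1-hydroxybutyl]-5-(tribromomethyl)furan-2(5H)-one (both C5 epimers), via trimethylsilyl ether 7 (not isolated), via magnesium carbenoid 8 (not isolated), via magnesium alkoxide 9 (not isolated), via silylated lactone 10 (not isolated)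
Conditions: (Me3Si)2NH (0.7 equiv), Me3SiCl (2 mol %), CH2Cl2, rt, evaporate; iPrMgCl·LiCl (1.05 equiv), THF, −78 °C, 30 min; Br3CCHO (1.3 equiv), −78 → 0 °C; 1 M HCl, THF, rt
Reagents that add atoms: tribromoacetaldehyde 6, O=CC(Br)(Br)Br; hexamethyldisilazane, C[Si](C)(C)N[Si](C)(C)C; iPrMgCl·LiCl, CC(C)[Mg]Cl.[Li]Cl
Why: Proposed new method: transient O-silylation by the disilazane (so that no alkoxide can direct the exchange) lets iPrMgCl·LiCl exchange the bromine cis to the ester, where the new C–Mg bond is chelated by the ester carbonyl, giving a β-magnesiated acrylate, that is a homoenolate-type (d3) carbanion on the normally electrophilic β-carbon, which adds to the aldehyde carbon of bromal and whose alkoxide lactonises onto the cis ester (5-exo-trig), the closest known reaction type being Br/Mg exchange of ester-substituted 1,1-dibromoalkenes to chelated magnesium carbenoids that add to aldehydes and close to 4-bromobutenolides; the Me3Si group sits only on 7 to 10 and the MgCl unit only on 8 and 9, the acid work-up cleaving the silyl ether so that neither remains in 11, the (R)-carbinol is not touched and the new C5 center (both epimers) is erased in step 5.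

Step 5
Reactants: 11 4-bromo-3-[(1R)-1-hydroxybutyl]-5-(tribromomethyl)furan-2(5H)-one
Product: 12 4-bromo-5-(dibromomethylene)-3-[(1R)-1-hydroxybutyl]furan-2(5H)-one
Conditions: iPr2NEt (1.5 equiv), CH2Cl2, 0 °C → rt; aqueous wash
Reagents that add atoms: none
Why: E1cB dehydrobromination: the hindered amine removes the acidic C5–H (γ to the lactone carbonyl, next to CBr3) to give an aromatic 2-oxidofuran that expels bromide from the CBr3 group, forming the exocyclic C=CBr2 without touching the non-acidic (R)-carbinol center.

**Compound list**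
1 | ethyl 3-oxohexanoate | CCCC(=O)CC(=O)OCC | starting material
2 | ethyl 2,3-dioxohexanoate | CCCC(=O)C(=O)C(=O)OCC | intermediate
3 | carbon tetrabromide | BrC(Br)(Br)Br | starting material
4 | ethyl 2-(dibromomethylene)-3-oxohexanoate | CCCC(=O)C(=C(Br)Br)C(=O)OCC | intermediate
5 | ethyl (3R)-2-(dibromomethylene)-3-hydroxyhexanoate | CCC[C@@H](O)C(=C(Br)Br)C(=O)OCC | intermediate
6 | tribromoacetaldehyde (bromal) | O=CC(Br)(Br)Br | starting material
7 | ethyl (3R)-2-(dibromomethylene)-3-(trimethylsilyloxy)hexanoate | CCC[C@@H](O[Si](C)(C)C)C(=C(Br)Br)C(=O)OCC | intermediate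
8 | chloro[(1E,3R)-1-bromo-2-(ethoxycarbonyl)-3-(trimethylsilyloxy)hex-1-en-1-yl]magnesium (as its LiCl complex; Mg cis to the ester) | CCC[C@@H](O[Si](C)(C)C)/C(C(=O)OCC)=C(\Br)[Mg]Cl | intermediate
9 | ethyl (2E)-3,5,5,5-tetrabromo-4-[(chloromagnesio)oxy]-2-[(1R)-1-(trimethylsilyloxy)butyl]pent-2-enoate (C4 epimers) | CCC[C@@H](O[Si](C)(C)C)/C(C(=O)OCC)=C(\Br)C(O[Mg]Cl)C(Br)(Br)Br | intermediate
10 | 4-bromo-5-(tribromomethyl)-3-[(1R)-1-(trimethylsilyloxy)butyl]furan-2(5H)-one (C5 epimers) | CCC[C@@H](O[Si](C)(C)C)C1=C(Br)C(C(Br)(Br)Br)OC1=O | intermediate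
11 | 4-bromo-3-[(1R)-1-hydroxybutyl]-5-(tribromomethyl)furan-2(5H)-one (C5 epimers) | CCC[C@@H](O)C1=C(Br)C(C(Br)(Br)Br)OC1=O | intermediate
12 | 4-bromo-5-(dibromomethylene)-3-[(1R)-1-hydroxybutyl]furan-2(5H)-one | CCC[C@@H](O)C1=C(Br)C(=C(Br)Br)OC1=O | target

**Step count and risks**
Total step count: 5.
Longest linear sequence: 5 steps (1 → 2 → 4 → 5 → 11 → 12).
Steps most likely to fail: 4, 2 and 3.

Most at risk is step 4: bromal may hand a bromine to the carbenoid instead of accepting it at carbon, or the tribromomethyl alkoxide may collapse before it lactonises. The fallback sets out from 5 and comes back at 11. Compound 5 is silylated and exchanged exactly as before (7, then 8), but 8 is formylated with DMF (−78 → −20 °C) to the silylated aldehyde ethyl (2E)-3-bromo-4-oxo-2-[(1R)-1-(trimethylsilyloxy)butyl]but-2-enoate F1. 1 M HCl work-up then gives the hydroxy aldehyde ethyl (2E)-3-bromo-2-[(1R)-1-hydroxybutyl]-4-oxobut-2-enoate F2. Tribromomethyl anion is then made without any organometallic (Br3CCO2Na, Br3CCO2H, DMSO, rt, decarboxylation) and adds to the aldehyde to give the hydroxy ester ethyl (2E)-3,5,5,5-tetrabromo-4-hydroxy-2-[(1R)-1-hydroxybutyl]pent-2-enoate F3, which lactonises (cat. p-toluenesulfonic acid, CH2Cl2) to 11. The C4–C5 bond is still made by the same β-carbanion, but bromal never meets a Grignard reagent.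

Next is step 2: the tricarbonyl hydrates easily, PPh3 can attack it, and the olefination could go to the wrong carbonyl. The fallback sets out from 2 and comes back at 4. Br3CCO2Na and Br3CCO2H in DMSO add tribromomethyl anion to the central carbonyl (the one that hydrates) to give the carbinol ethyl 2-hydroxy-3-oxo-2-(tribromomethyl)hexanoate F4. Ac2O, pyridine and 4-(dimethylamino)pyridine give the acetate ethyl 2-acetoxy-3-oxo-2-(tribromomethyl)hexanoate F5. Zn dust in AcOH–THF at 0 °C inserts into a C–Br bond and expels the acetate (reductive 1,2-elimination) to give 4. Olefination is thus replaced by addition and reductive elimination, with no phosphorus reagent.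

Third is step 3: the enantioselectivity of the CBS reduction on this crowded, electron-poor enone is untested. The fallback sets out from 4 and comes back at 5. Luche reduction (NaBH4, CeCl3·7H2O, MeOH, −40 °C) gives the racemic alcohol ethyl 2-(dibromomethylene)-3-hydroxyhexanoate F6. Burkholderia cepacia lipase with vinyl acetate in tert-butyl methyl ether at 30 °C acylates the (R)-enantiomer (Kazlauskas rule: dibromovinyl ester arm large, propyl medium) to the acetate ethyl (3R)-3-acetoxy-2-(dibromomethylene)hexanoate F7. F7 is separated by chromatography from the slow-reacting alcohol ethyl (3S)-2-(dibromomethylene)-3-hydroxyhexanoate F8. The same lipase in pH 7 phosphate buffer–acetone hydrolyses F7 to 5, which raises the ee once more.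

**Further compounds**
F1 | step 4 | ethyl (2E)-3-bromo-4-oxo-2-[(1R)-1-(trimethylsilyloxy)butyl]but-2-enoate | CCC[C@@H](O[Si](C)(C)C)/C(C(=O)OCC)=C(\Br)C=O
F2 | step 4 | ethyl (2E)-3-bromo-2-[(1R)-1-hydroxybutyl]-4-oxobut-2-enoate | CCC[C@@H](O)/C(C(=O)OCC)=C(\Br)C=O
F3 | step 4 | ethyl (2E)-3,5,5,5-tetrabromo-4-hydroxy-2-[(1R)-1-hydroxybutyl]pent-2-enoate (C4 epimers) | CCC[C@@H](O)/C(C(=O)OCC)=C(\Br)C(O)C(Br)(Br)Br
F4 | step 2 | ethyl 2-hydroxy-3-oxo-2-(tribromomethyl)hexanoate (racemic) | CCCC(=O)C(O)(C(Br)(Br)Br)C(=O)OCC
F5 | step 2 | ethyl 2-acetoxy-3-oxo-2-(tribromomethyl)hexanoate (racemic) | CCCC(=O)C(OC(C)=O)(C(Br)(Br)Br)C(=O)OCC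
F6 | step 3 | ethyl 2-(dibromomethylene)-3-hydroxyhexanoate (racemic) | CCCC(O)C(=C(Br)Br)C(=O)OCC
F7 | step 3 | ethyl (3R)-3-acetoxy-2-(dibromomethylene)hexanoate | CCC[C@@H](OC(C)=O)C(=C(Br)Br)C(=O)OCC
F8 | step 3 | ethyl (3S)-2-(dibromomethylene)-3-hydroxyhexanoate | CCC[C@H](O)C(=C(Br)Br)C(=O)OCC
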